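**Plan** (abietane numbering: ring A = C1–C5 and C10; C20 = OCH2; C7 = benzylic OCH; arene = C8, C9, C11–C14, with the catechol on C11/C12 and isopropyl on C13)
- Retrosynthesis: remove the benzyl groups and the acetyl group, then cut C9–C10 and C4–C5 in one operation. This unravels rings A and B to a 2-aryl-3,6-dihydro-2H-pyran that carries a 2-silyloxy-4-methylpent-4-enyl chain on C10.
- The pyran is cut at C5=C10 (metathesis), C10–C1 (alkenyllithium plus epoxide), O–C20 (Williamson) and C6–C7 (allylation of an aryl aldehyde).
- Enabling feature: the ether ring (O, C20, C10, C5, C6, C7) holds C10 and the aryl-bearing C7 in a 1,4 relation. A radical relayed from C4 through C5=C10 to C10 is therefore bridged by the arene unit C8–C9, giving the benzo-fused 2-oxabicyclo[2.2.2]octane.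
- Forward order: aryl aldehyde, C7 carbinol, open-chain triene ether, oxygen ring (metathesis), then ring A followed by ring B and the isochroman ring (radical bicyclization), then acetate and debenzylation.
- Stereochemistry: C7 from Brown allylboration and C2 from (S)-epichlorohydrin; C5 from a chair transition state with the C2 silyloxy group equatorial; C10 from the C7 tether.

Key step: step 9

Remark (assumption): 3-bromo-4,5-dihydroxybenzaldehyde, isopropylzinc bromide solution, (−)-B-allyldiisopinocampheylborane solution, 2,3-dibromopropene, (S)-epichlorohydrin and isopropenylmagnesium bromide solution are taken as commercial.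

Step 1
Reactants: 1 3-bromo-4,5-dihydroxybenzaldehyde
Product: 2 3,4-bis(benzyloxy)-5-bromobenzaldehyde
Conditions: BnBr, K2CO3, DMF, 60 °C
Reagents that add atoms: benzyl bromide, BrCc1ccccc1
Why: Williamson etherification of both phenols with a reactive benzylic bromide under carbonate base should proceed cleanly, the aldehyde being inert.

Step 2
Reactants: 2 3,4-bis(benzyloxy)-5-bromobenzaldehyde; 3 isopropylzinc bromide
Product: 4 3,4-bis(benzyloxy)-5-isopropylbenzaldehyde
Conditions: Pd(OAc)2 (2 mol %), CPhos (4 mol %), THF/toluene, rt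
Reagents that add atoms: none
Why: Negishi coupling of a secondary alkylzinc halide with an aryl bromide, in which the bulky biarylphosphine favours reductive elimination over β-hydride elimination so that the branched isopropyl group is kept, and the organozinc does not add to the aldehyde.

Step 3
Reactants: 4 3,4-bis(benzyloxy)-5-isopropylbenzaldehyde; 5 (−)-B-allyldiisopinocampheylborane (from (+)-α-pinene)
Product: 6 (1S)-1-[3,4-bis(benzyloxy)-5-isopropylphenyl]but-3-en-1-ol
Conditions: Et2O, −78 °C; then NaOH, H2O2, rt
Reagents that add atoms: none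
Why: Brown asymmetric allylboration through a closed chair transition state, in which the reagent derived from (+)-α-pinene should deliver the allyl group to the aldehyde face that gives the (S)-carbinol (C7 of the target); alkaline peroxide frees the alcohol from boron.

Step 4
Reactants: 6 (1S)-1-[3,4-bis(benzyloxy)-5-isopropylphenyl]but-3-en-1-ol; 7 2,3-dibromopropene
Product: 8 1,2-bis(benzyloxy)-5-[(1S)-1-(2-bromoprop-2-en-1-yloxy)but-3-en-1-yl]-3-isopropylbenzene
Conditions: NaH, THF/DMF, 0 °C; then 7, Bu4NI (cat.), 0 °C to rt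
Reagents that add atoms: none
Why: Williamson etherification in which the sodium alkoxide displaces the allylic bromide by SN2 while the vinylic bromide is inert; the carbinol stereocentre is not involved.

Step 5
Reactants: 9 (S)-epichlorohydrin; 10 isopropenylmagnesium bromide
Product: 12 (2S)-2-(2-methylprop-2-en-1-yl)oxirane, via (2S)-1-chloro-4-methylpent-4-en-2-ol 11 (not isolated)
Conditions: CuBr·SMe2 (5 mol %), THF, −40 °C; H2O; then crude 11, NaOH, Et2O, rt
Reagents that add atoms: none
Why: Copper-catalysed Grignard opening of the epoxide at its unsubstituted carbon followed by base-induced closure of the chlorohydrin; neither event touches the stereocentre, so the (S) configuration of 9 is carried over and becomes C2 of the target.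

Step 6
Reactants: 8 1,2-bis(benzyloxy)-5-[(1S)-1-(2-bromoprop-2-en-1-yloxy)but-3-en-1-yl]-3-isopropylbenzene; 12 (2S)-2-(2-methylprop-2-en-1-yl)oxirane
Product: 14 (4S)-6-[({(1S)-1-[3,4-bis(benzyloxy)-5-isopropylphenyl]but-3-en-1-yl}oxy)methyl]-2-methylhepta-1,6-dien-4-ol, via 2-lithioallyl ether 13 (not isolated)
Conditions: t-BuLi (2 equiv), Et2O, −78 °C; then 12, BF3·OEt2, −78 °C; H2O
Reagents that add atoms: none
Why: Bromine–lithium exchange gives the alkenyllithium, which should open the BF3-activated monosubstituted epoxide at its terminal carbon (SN2) faster than any proton transfer at −78 °C; the carbinol centre of 12 is untouched.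

Step 7
Reactants: 14 (4S)-6-[({(1S)-1-[3,4-bis(benzyloxy)-5-isopropylphenyl]but-3-en-1-yl}oxy)methyl]-2-methylhepta-1,6-dien-4-ol
Product: 15 tert-butyldimethylsilyl ether of 14
Conditions: TBSCl, imidazole, DMF, rt
Reagents that add atoms: tert-butyldimethylsilyl chloride, CC(C)(C)[Si](C)(C)Cl
Why: Standard silylation of a secondary alcohol, which installs a bulky, non-participating C2 substituent for step 9.

Step 8
Reactants: 15 tert-butyldimethylsilyl ether of 14
Product: 16 (2S)-2-[3,4-bis(benzyloxy)-5-isopropylphenyl]-5-[(2S)-2-(tert-butyldimethylsilyloxy)-4-methylpent-4-en-1-yl]-3,6-dihydro-2H-pyran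
Conditions: second-generation Grubbs catalyst (5 mol %), CH2Cl2 (0.005 M), 40 °C
Reagents that add atoms: none
Why: Ring-closing olefin metathesis, in which the ruthenium carbene loads on the monosubstituted alkene and closes the six-membered ring onto the nearer 1,1-disubstituted alkene with loss of ethene, while the remote isopropenyl group (ten-membered ring, or a tetrasubstituted cyclopentene) should stay intact; the ring fixes the C5=C10 geometry.

Step 9
Reactants: 16 (2S)-2-[3,4-bis(benzyloxy)-5-isopropylphenyl]-5-[(2S)-2-(tert-butyldimethylsilyloxy)-4-methylpent-4-en-1-yl]-3,6-dihydro-2H-pyran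
Product: 17 (2S,5S,7S,10R)-11,12-bis(benzyloxy)-2α-(tert-butyldimethylsilyloxy)-7β,20-epoxyabieta-8,11,13-triene
Conditions: (R,R)-N,N'-bis(3,5-di-tert-butylsalicylidene)-1,2-cyclohexanediaminocobalt (divalent cobalt, 5 mol %), N-fluoro-2,4,6-trimethylpyridinium triflate (1.5 equiv), PhSiH3 (1.2 equiv), HFIP, 0 °C
Reagents that add atoms: none
Why: Proposed new method: A trivalent cobalt hydride (formed from the salen complex, the N-fluoropyridinium oxidant and PhSiH3) transfers a hydrogen atom to the 1,1-disubstituted alkene only, and the tertiary C4 radical adds 6-endo-trig to C5 of the dihydropyran alkene (ring A), giving a tertiary C10 radical that lies 1,4 across the oxygen ring from the C7 aryl group; with that ring in a boat and the aryl group axial, C10 adds to the ortho carbon C9, and oxidation with loss of a proton restores the arene, so this one bond closes ring B and the isochroman ring together as the benzo-fused 2-oxabicyclo[2.2.2]octane (a six-membered closure onto the arene in both directions). The closest known reaction type is the cobalt-salen-catalysed, hydrogen-atom-transfer-initiated radical bicyclization of open-chain aryl polyenes to abietane-type tricycles; new here is that the relay alkene is endocyclic and the arene terminator is a substituent of the same ring, so that the termination is bridging. C5 is set in the chair transition state of the first closure, in which the C2 silyloxy group is equatorial (an axial group would meet the axial C4 methyl group) and the chain approaches the alkene face remote from the aryl group; C10 is set by the tether, because C9 can reach only the face of C10 on which the C7 aryl group stands, which makes the overall addition across C5=C10 anti and the A/B junction trans. The step needs chemoselectivity for the terminal alkene (trisubstituted alkenes are poor hydrogen-atom acceptors), 6-endo over 5-exo closure (5-exo would require attack at the fully substituted C10) and attack at C9 and not C14 (C14 is flanked by the isopropyl group, C9 is activated by the ortho C11 benzyloxy group). A radical relay is chosen over a cationic one because a C10 cation would be prone to a 1,2-hydride shift from C20 and strong acid would ionise the p-alkoxybenzylic C7–O bond. The product has the ring system of the natural 7,20-epoxyabietanes, so the closure should build no unusual strain.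

Step 10
Reactants: 17 (2S,5S,7S,10R)-11,12-bis(benzyloxy)-2α-(tert-butyldimethylsilyloxy)-7β,20-epoxyabieta-8,11,13-triene
Product: 18 (2S,5S,7S,10R)-11,12-bis(benzyloxy)-7β,20-epoxyabieta-8,11,13-trien-2α-ol
Conditions: TBAF, THF, rt
Reagents that add atoms: none
Why: Fluoride-mediated cleavage of the Si–O bond, which should leave the ethers and all stereocentres untouched.

Step 11
Reactants: 18 (2S,5S,7S,10R)-11,12-bis(benzyloxy)-7β,20-epoxyabieta-8,11,13-trien-2α-ol
Product: 19 (2S,5S,7S,10R)-11,12-bis(benzyloxy)-7β,20-epoxyabieta-8,11,13-trien-2α-yl acetate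
Conditions: Ac2O, pyridine, DMAP (cat.), CH2Cl2, rt
Reagents that add atoms: acetic anhydride, CC(=O)OC(C)=O
Why: DMAP-catalysed acylation of the unhindered equatorial secondary alcohol, the only free hydroxyl group.

Step 12
Reactants: 19 (2S,5S,7S,10R)-11,12-bis(benzyloxy)-7β,20-epoxyabieta-8,11,13-trien-2α-yl acetate
Product: 20 (2S,5S,7S,10R)-11,12-dihydroxy-7β,20-epoxyabieta-8,11,13-trien-2α-yl acetate (target)
Conditions: H2 (1 atm), Pd/C (10 wt %), EtOAc, rt; work-up under argon
Reagents that add atoms: none
Why: Hydrogenolysis of the two aryl benzyl ethers on palladium should be much faster than cleavage of the hindered, bridging secondary benzylic dialkyl ether at C7, and the acetate is inert.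

**Compound list**
1 | 3-bromo-4,5-dihydroxybenzaldehyde | O=Cc1cc(O)c(O)c(Br)c1 | starting material
2 | 3,4-bis(benzyloxy)-5-bromobenzaldehyde | O=Cc1cc(Br)c(OCc2ccccc2)c(OCc2ccccc2)c1 | intermediate
3 | isopropylzinc bromide | CC(C)[Zn]Br | starting material
4 | 3,4-bis(benzyloxy)-5-isopropylbenzaldehyde | O=Cc1cc(C(C)C)c(OCc2ccccc2)c(OCc2ccccc2)c1 | intermediate
5 | (−)-B-allyldiisopinocampheylborane | C=CCB([C@@H]1C[C@@H]2C[C@H]([C@H]1C)C2(C)C)[C@@H]1C[C@@H]2C[C@H]([C@H]1C)C2(C)C | starting material
6 | (1S)-1-[3,4-bis(benzyloxy)-5-isopropylphenyl]but-3-en-1-ol | C=CC[C@H](O)c1cc(C(C)C)c(OCc2ccccc2)c(OCc2ccccc2)c1 | intermediate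
7 | 2,3-dibromopropene | C=C(Br)CBr | starting material
8 | 1,2-bis(benzyloxy)-5-[(1S)-1-(2-bromoprop-2-en-1-yloxy)but-3-en-1-yl]-3-isopropylbenzene | C=CC[C@H](OCC(Br)=C)c1cc(C(C)C)c(OCc2ccccc2)c(OCc2ccccc2)c1 | intermediate
9 | (S)-epichlorohydrin | ClC[C@@H]1CO1 | starting material
10 | isopropenylmagnesium bromide | CC(=C)[Mg]Br | starting material
11 | (2S)-1-chloro-4-methylpent-4-en-2-ol | ClC[C@@H](O)CC(C)=C | intermediate
12 | (2S)-2-(2-methylprop-2-en-1-yl)oxirane | C=C(C)C[C@H]1CO1 | intermediate
13 | 2-lithioallyl ether formed from 8 (lithium in place of bromine) | C=CC[C@H](OCC([Li])=C)c1cc(C(C)C)c(OCc2ccccc2)c(OCc2ccccc2)c1 | intermediate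
14 | (4S)-6-[({(1S)-1-[3,4-bis(benzyloxy)-5-isopropylphenyl]but-3-en-1-yl}oxy)methyl]-2-methylhepta-1,6-dien-4-ol | C=CC[C@H](OCC(=C)C[C@@H](O)CC(C)=C)c1cc(C(C)C)c(OCc2ccccc2)c(OCc2ccccc2)c1 | intermediate
15 | tert-butyldimethylsilyl ether of 14 (4S, 1'S) | C=CC[C@H](OCC(=C)C[C@@H](O[Si](C)(C)C(C)(C)C)CC(C)=C)c1cc(C(C)C)c(OCc2ccccc2)c(OCc2ccccc2)c1 | intermediate
16 | (2S)-2-[3,4-bis(benzyloxy)-5-isopropylphenyl]-5-[(2S)-2-(tert-butyldimethylsilyloxy)-4-methylpent-4-en-1-yl]-3,6-dihydro-2H-pyran | C=C(C)C[C@H](O[Si](C)(C)C(C)(C)C)CC1=CC[C@H](OC1)c1cc(C(C)C)c(OCc2ccccc2)c(OCc2ccccc2)c1 | intermediate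
17 | (2S,5S,7S,10R)-11,12-bis(benzyloxy)-2α-(tert-butyldimethylsilyloxy)-7β,20-epoxyabieta-8,11,13-triene | CC(C)(C)[Si](C)(C)O[C@H]1CC(C)(C)[C@@H]2C[C@@H]3OC[C@@]2(C1)c1c3cc(C(C)C)c(OCc2ccccc2)c1OCc1ccccc1 | intermediate
18 | (2S,5S,7S,10R)-11,12-bis(benzyloxy)-7β,20-epoxyabieta-8,11,13-trien-2α-ol | O[C@H]1CC(C)(C)[C@@H]2C[C@@H]3OC[C@@]2(C1)c1c3cc(C(C)C)c(OCc2ccccc2)c1OCc1ccccc1 | intermediate
19 | (2S,5S,7S,10R)-11,12-bis(benzyloxy)-7β,20-epoxyabieta-8,11,13-trien-2α-yl acetate | CC(=O)O[C@H]1CC(C)(C)[C@@H]2C[C@@H]3OC[C@@]2(C1)c1c3cc(C(C)C)c(OCc2ccccc2)c1OCc1ccccc1 | intermediate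
20 | (2S,5S,7S,10R)-11,12-dihydroxy-7β,20-epoxyabieta-8,11,13-trien-2α-yl acetate | CC(=O)O[C@H]1CC(C)(C)[C@@H]2C[C@@H]3OC[C@@]2(C1)c1c3cc(C(C)C)c(O)c1O | target

**Step count**
Total: 12 steps. Longest linear sequence: 11 steps (compound 1 to compound 20 through steps 1–4 and 6–12); the epoxide branch (step 5) joins at step 6.

**Steps most likely to fail**

1. Step 9 (the proposed new method).
   - What may go wrong: the first ring closure may occur on the wrong face of the pyran alkene, giving a C10 radical that cannot reach the arene. The bridging closure, which needs a boat with an axial aryl group, may be outrun by back hydrogen-atom transfer or by oxidation of the C10 radical followed by hydride shift from C20. Closure may occur at C14 in place of C9. The benzylic C7–O bond may ionise in the acidic fluorinated solvent.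
   - Fallback with known chemistry, setting out from 16 and returning at 17: ionic hydrogenolysis of the p-alkoxybenzylic C7–O bond of 16 (Et3SiH, BF3·OEt2, CH2Cl2, −78 °C) should open the pyran to (2Z)-5-[3,4-bis(benzyloxy)-5-isopropylphenyl]-2-[(2S)-2-(tert-butyldimethylsilyloxy)-4-methylpent-4-en-1-yl]pent-2-en-1-ol F1, whose alkene geometry is the one fixed by the former ring. MnO2 in CH2Cl2 should give the corresponding enal, (2Z)-5-[3,4-bis(benzyloxy)-5-isopropylphenyl]-2-[(2S)-2-(tert-butyldimethylsilyloxy)-4-methylpent-4-en-1-yl]pent-2-enal F2. The same divalent cobalt salen complex, oxidant and silane as in step 9 should then effect the known radical bicyclization of this open-chain aryl polyene with an electron-poor relay alkene, the equatorial C2 silyloxy group controlling C5 and C10, to give 11,12-bis(benzyloxy)-2α-(tert-butyldimethylsilyloxy)abieta-8,11,13-trien-20-al F3. NaBH4 in MeOH should reduce it to 11,12-bis(benzyloxy)-2α-(tert-butyldimethylsilyloxy)abieta-8,11,13-trien-20-ol F4. DDQ (CH2Cl2, pH 7 buffer) should abstract hydride from C7 (para to the C12 benzyloxy group), and the axial C20 hydroxyl group should close the ether from the β face to give 17.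

2. Step 6.
   - What may go wrong: proton transfer from the benzylic, oxygen-bearing C7–H to the alkenyllithium followed by Wittig rearrangement, or β-elimination of the alkoxide from the 2-lithioallyl ether to an allene, may compete with epoxide opening.
   - Fallback, setting out from 12 and 6 and returning at 15 (it replaces steps 4, 6 and 7, and the organometallic is made on a fragment without the benzylic ether): the Grignard reagent of (2-bromoallyl)trimethylsilane (Mg, THF; CuBr·SMe2 cat.) should open 12 at its terminal carbon to give (4S)-2-methyl-6-[(trimethylsilyl)methyl]hepta-1,6-dien-4-ol F5. TBSCl and imidazole should give its silyl ether, tert-butyl({(4S)-2-methyl-6-[(trimethylsilyl)methyl]hepta-1,6-dien-4-yl}oxy)dimethylsilane F6. NBS in CH2Cl2 at −78 °C should effect bromodesilylation with allylic transposition (the two allyl termini are equivalent) to give {[(4S)-6-(bromomethyl)-2-methylhepta-1,6-dien-4-yl]oxy}(tert-butyl)dimethylsilane F7. Alkylation of the sodium alkoxide of 6 (NaH, THF/DMF) with F7 should give 15 directly.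

3. Step 12.
   - What may go wrong: hydrogenolysis may continue into the bridging benzylic C7–O bond, and the free catechol may oxidise in air during isolation.
   - Fallback, setting out from 19 and ending at 20: non-reductive, Lewis-acid debenzylation with BCl3 and pentamethylbenzene as cation scavenger in CH2Cl2 at −78 °C, then methanol quench under argon. This fallback makes no new compound (F0).

**Further compounds**
F1 | step 9 | (2Z)-5-[3,4-bis(benzyloxy)-5-isopropylphenyl]-2-[(2S)-2-(tert-butyldimethylsilyloxy)-4-methylpent-4-en-1-yl]pent-2-en-1-ol | OC/C(C[C@@H](O[Si](C)(C)C(C)(C)C)CC(C)=C)=C\CCc1cc(C(C)C)c(OCc2ccccc2)c(OCc2ccccc2)c1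
F2 | step 9 | (2Z)-5-[3,4-bis(benzyloxy)-5-isopropylphenyl]-2-[(2S)-2-(tert-butyldimethylsilyloxy)-4-methylpent-4-en-1-yl]pent-2-enal | O=C/C(C[C@@H](O[Si](C)(C)C(C)(C)C)CC(C)=C)=C\CCc1cc(C(C)C)c(OCc2ccccc2)c(OCc2ccccc2)c1
F3 | step 9 | 11,12-bis(benzyloxy)-2α-(tert-butyldimethylsilyloxy)abieta-8,11,13-trien-20-al | CC(C)(C)[Si](C)(C)O[C@H]1CC(C)(C)[C@@H]2CCc3cc(C(C)C)c(OCc4ccccc4)c(OCc4ccccc4)c3[C@@]2(C=O)C1
F4 | step 9 | 11,12-bis(benzyloxy)-2α-(tert-butyldimethylsilyloxy)abieta-8,11,13-trien-20-ol | CC(C)(C)[Si](C)(C)O[C@H]1CC(C)(C)[C@@H]2CCc3cc(C(C)C)c(OCc4ccccc4)c(OCc4ccccc4)c3[C@@]2(CO)C1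
F5 | step 6 | (4S)-2-methyl-6-[(trimethylsilyl)methyl]hepta-1,6-dien-4-ol | C[Si](C)(C)CC(=C)C[C@@H](O)CC(C)=C
F6 | step 6 | tert-butyl({(4S)-2-methyl-6-[(trimethylsilyl)methyl]hepta-1,6-dien-4-yl}oxy)dimethylsilane | C[Si](C)(C)CC(=C)C[C@@H](O[Si](C)(C)C(C)(C)C)CC(C)=C
F7 | step 6 | {[(4S)-6-(bromomethyl)-2-methylhepta-1,6-dien-4-yl]oxy}(tert-butyl)dimethylsilane | BrCC(=C)C[C@@H](O[Si](C)(C)C(C)(C)C)CC(C)=C
F0 | step 12 | none | none
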